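## Retrosynthetic overview
1. The dihydrofuran C2–O bond is made last. The 4'-phenoxide opens a threo epoxy alcohol 5-exo-tet with inversion, and global O-deallylation triggers this closure.
2. The epoxy alcohol comes from a 3'-iodoflavone, prenal and one oxygen atom in one flask. A catalytic asymmetric aryl addition sets C3, and an alkoxide-directed epoxidation sets the precursor of C2.
3. Ring C comes from a 2'-hydroxychalcone by oxa-Michael closure and dehydrogenation (chalcone to flavanone to flavone).
4. The chalcone comes from a Claisen–Schmidt union of diallyl phloroacetophenone (ring A) with an iodo-prenyl benzaldehyde (ring B). The ring B aldehyde is made by phenoxide C-prenylation.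
5. Ring order: rings A and B are bought, ring C is formed first, and the dihydrofuran ring is formed last.

Assumption: the SMILES is read as (2S,3S), meaning 3-OH and 2-C(CH3)2OH are trans on the dihydrofuran, and 4-hydroxy-3-iodobenzaldehyde is taken as a catalogue compound.

## Route

Step 1
Reactants: 1 4-hydroxy-3-iodobenzaldehyde; 2 prenyl bromide (1-bromo-3-methylbut-2-ene)
Product: 3 4-hydroxy-3-iodo-5-(3-methylbut-2-enyl)benzaldehyde
Conditions: KOH, H2O, 25 °C
Reagents that add atoms: prenyl bromide (2), CC(C)=CCBr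
Why: In water the phenoxide oxygen is hydrogen-bonded, so the soft allylic bromide alkylates the only free ortho carbon (phenoxide ortho-C-alkylation, the laboratory version of aromatic prenyl transfer), and the O-prenyl ether is the separable by-product.

Step 2
Reactants: 3 4-hydroxy-3-iodo-5-(3-methylbut-2-enyl)benzaldehyde; 4 allyl bromide (3-bromoprop-1-ene)
Product: 5 4-(allyloxy)-3-iodo-5-(3-methylbut-2-enyl)benzaldehyde
Conditions: K2CO3, DMF, 40 °C
Reagents that add atoms: allyl bromide (4), C=CCBr
Why: A Williamson ether synthesis masks the acidic phenol so that it cannot cyclise onto the prenyl group, slow the aldol or quench the later Grignard reagent.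

Step 3
Reactants: 6 2,4,6-trihydroxyacetophenone; 4 allyl bromide
Product: 7 1-[2-hydroxy-4,6-bis(allyloxy)phenyl]ethanone
Conditions: K2CO3 (2.2 equiv), 4 (2.1 equiv), acetone, reflux
Reagents that add atoms: allyl bromide (4), C=CCBr
Why: This is a Williamson ether synthesis in which the hydroxyl hydrogen-bonded to the ketone stays free, leaving exactly the 2'-OH needed for ring C.

Step 4
Reactants: 5 4-(allyloxy)-3-iodo-5-(3-methylbut-2-enyl)benzaldehyde; 7 1-[2-hydroxy-4,6-bis(allyloxy)phenyl]ethanone
Product: 8 (E)-1-[2-hydroxy-4,6-bis(allyloxy)phenyl]-3-[4-(allyloxy)-3-iodo-5-(3-methylbut-2-enyl)phenyl]prop-2-en-1-one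
Conditions: KOH, EtOH, 25 °C
Reagents that add atoms: none
Why: A Claisen–Schmidt condensation of a non-enolisable aldehyde carrying no free phenol gives the conjugated (E)-chalcone, and aryl iodide, allyl ethers and prenyl are inert to ethanolic KOH.

Step 5
Reactants: 8 the (E)-2'-hydroxychalcone
Product: 10 5,7-bis(allyloxy)-2-[4-(allyloxy)-3-iodo-5-(3-methylbut-2-enyl)phenyl]-4H-chromen-4-one, via racemic flavanone 9 (not isolated)
Conditions: DDQ (1.5 equiv), 1,4-dioxane, reflux
Reagents that add atoms: none
Why: The acidic hydroquinone formed from DDQ equilibrates 8 with flavanone 9 by 6-endo oxa-Michael addition (the chalcone isomerase step), and DDQ then takes hydride from the oxygen- and aryl-stabilised C2–H (the flavone synthase step, DDQ cyclodehydrogenation), while the twisted, doubly ortho-flanked 4'-O-allyl group activates the prenyl CH2 only weakly; I2/DMSO is avoided because it cleaves aryl allyl ethers, and no stereocentre remains.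

Step 6
Reactants: 10 the 3'-iodoflavone; 11 3-methylbut-2-enal (prenal); 12 tert-butyl hydroperoxide
Product: 16 5,7-bis(allyloxy)-2-{4-(allyloxy)-3-[(S)-[(2R)-3,3-dimethyloxiran-2-yl](hydroxy)methyl]-5-(3-methylbut-2-enyl)phenyl}-4H-chromen-4-one, via arylmagnesium chloride 13 (not isolated), via aryltitanium triisopropoxide 14 (not isolated), via (R)-allylic alcohol 15 (not isolated)
Conditions: i-PrMgCl·LiCl, THF, −40 °C; Ti(OiPr)4 (3 equiv), (S)-H8-BINOL (10 mol %), 11 (2 equiv), THF/CH2Cl2, −20 to 0 °C; then 12 (decane solution, 2 equiv), −20 °C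
Reagents that add atoms: 3-methylbut-2-enal (11), CC(C)=CC=O; tert-butyl hydroperoxide (12), CC(C)(C)OO
Why: Proposed new method: iodine–magnesium exchange (faster at −40 °C than Grignard attack on the vinylogous-ester carbonyl of the flavone) followed by transmetalation gives an aryltitanium that adds only to the aldehyde, the (S)-BINOLate–titanium catalyst directs Si-face attack on 11 to set the (R)-carbinol (the later C3), and the titanium allylic alkoxide so formed binds 12 and, with its carbinol H held in the alkene plane by allylic 1,3-strain against the Z-methyl, delivers oxygen syn to its own C–O bond to set the (R)-epoxide carbon (threo, about 9:1) while the unbound prenyl and allyl olefins stay untouched; the closest known reaction types are the BINOLate–titanium-catalysed arylation of aldehydes with functionalised Grignard reagents and the one-pot carbonyl addition/titanium-directed epoxidation of metal allylic alkoxides.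

Step 7
Reactants: 16 the tri-O-allyl threo epoxy alcohol
Product: 18 5,7-dihydroxy-2-[(2S,3S)-3-hydroxy-2-(2-hydroxypropan-2-yl)-7-(3-methylbut-2-enyl)-2,3-dihydro-1-benzofuran-5-yl]-4H-chromen-4-one, via triphenol epoxy alcohol 17 (not isolated)
Conditions: Pd(PPh3)4 (5 mol %), K2CO3, MeOH, 25 to 45 °C
Reagents that add atoms: none
Why: Tsuji–Trost deallylation by zerovalent palladium frees all three phenols, and carbonate ionises only the phenols and not the carbinol (so no Payne shift), so the 4'-phenoxide opens the neighbouring epoxide at its secondary carbon in the base-favoured 5-exo-tet mode (the epoxide-opening closure assumed for hydroxyisopropyl-dihydrofurans in nature) with clean inversion, turning the (R)-epoxide carbon into (2S), trans to the untouched (3S)-OH.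

## Compound list
1 | 4-hydroxy-3-iodobenzaldehyde | O=Cc1ccc(O)c(I)c1 | starting material
2 | prenyl bromide (1-bromo-3-methylbut-2-ene) | CC(C)=CCBr | starting material
3 | 4-hydroxy-3-iodo-5-(3-methylbut-2-enyl)benzaldehyde | O=Cc1cc(I)c(O)c(CC=C(C)C)c1 | intermediate
4 | allyl bromide | C=CCBr | starting material
5 | 4-(allyloxy)-3-iodo-5-(3-methylbut-2-enyl)benzaldehyde | O=Cc1cc(I)c(OCC=C)c(CC=C(C)C)c1 | intermediate
6 | 2,4,6-trihydroxyacetophenone | CC(=O)c1c(O)cc(O)cc1O | starting material
7 | 1-[2-hydroxy-4,6-bis(allyloxy)phenyl]ethanone | CC(=O)c1c(O)cc(OCC=C)cc1OCC=C | intermediate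
8 | (E)-2'-hydroxy-4',6',4-tris(allyloxy)-3-iodo-5-prenylchalcone | O=C(/C=C/c1cc(I)c(OCC=C)c(CC=C(C)C)c1)c1c(O)cc(OCC=C)cc1OCC=C | intermediate
9 | racemic 5,7-bis(allyloxy)-2-[4-(allyloxy)-3-iodo-5-prenylphenyl]chroman-4-one (not isolated) | O=C1CC(c2cc(I)c(OCC=C)c(CC=C(C)C)c2)Oc2cc(OCC=C)cc(OCC=C)c21 | intermediate
10 | 5,7-bis(allyloxy)-2-[4-(allyloxy)-3-iodo-5-prenylphenyl]-4H-chromen-4-one | O=c1cc(-c2cc(I)c(OCC=C)c(CC=C(C)C)c2)oc2cc(OCC=C)cc(OCC=C)c12 | intermediate
11 | 3-methylbut-2-enal (prenal) | CC(C)=CC=O | starting material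
12 | tert-butyl hydroperoxide | CC(C)(C)OO | starting material
13 | 3'-chloromagnesio analogue of 10 (not isolated) | O=c1cc(-c2cc([Mg]Cl)c(OCC=C)c(CC=C(C)C)c2)oc2cc(OCC=C)cc(OCC=C)c12 | intermediate
14 | 3'-triisopropoxytitanio analogue of 10 (not isolated) | O=c1cc(-c2cc([Ti](OC(C)C)(OC(C)C)OC(C)C)c(OCC=C)c(CC=C(C)C)c2)oc2cc(OCC=C)cc(OCC=C)c12 | intermediate
15 | 5,7-bis(allyloxy)-2-{4-(allyloxy)-3-[(1R)-1-hydroxy-3-methylbut-2-enyl]-5-prenylphenyl}-4H-chromen-4-one (formed as its titanium alkoxide, not isolated) | O=c1cc(-c2cc(CC=C(C)C)c(OCC=C)c([C@H](O)C=C(C)C)c2)oc2cc(OCC=C)cc(OCC=C)c12 | intermediate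
16 | tri-O-allyl threo epoxy alcohol, carbinol (S), epoxide CH (R) | O=c1cc(-c2cc(CC=C(C)C)c(OCC=C)c([C@H](O)[C@H]3OC3(C)C)c2)oc2cc(OCC=C)cc(OCC=C)c12 | intermediate
17 | 2-{3-[(S)-[(2R)-3,3-dimethyloxiran-2-yl](hydroxy)methyl]-4-hydroxy-5-prenylphenyl}-5,7-dihydroxy-4H-chromen-4-one (not isolated) | O=c1cc(-c2cc(CC=C(C)C)c(O)c([C@H](O)[C@H]3OC3(C)C)c2)oc2cc(O)cc(O)c12 | intermediate
18 | CNP0172554.1, (2S,3S), trans | CC(C)=CCc1cc(-c2cc(=O)c3c(O)cc(O)cc3o2)cc2c1O[C@H](C(C)(C)O)[C@H]2O | target

## Count and risks
Total step count: 7. Longest linear sequence: 6 (steps 1, 2, 4, 5, 6, 7).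

Steps most likely to fail, in order: 6, 5, 1.

**Step 6.** Possible failures:
- attack of the Grignard reagent on the flavone
- low ee with the ortho-alkoxy aryltitanium
- an unclean telescoped epoxidation

The fallback sets out from 10 and comes back at 16.
- A Nozaki–Hiyama–Kishi coupling of 10 with 11 (CrCl2, 1 % NiCl2, DMF, 25 °C) makes the same C–C bond without any aryl magnesium or titanium species. It gives the racemic allylic alcohol F1.
- MnO2 in CH2Cl2 oxidises F1 to the aryl 2-methylprop-1-enyl ketone F2.
- Corey–Bakshi–Shibata reduction gives 15, now isolated. The conditions are (S)-methyl oxazaborolidine, catecholborane, toluene, −78 °C, with the aryl as the large group.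
- VO(acac)2/t-BuOOH in CH2Cl2 at 0 °C then gives 16 by the same 1,3-strain-controlled threo delivery.

**Step 5.** Possible failures:
- aurone formation
- DDQ attack at the prenyl CH2

The fallback sets out from 8 and comes back at 10.
- Ring C alone is closed with NaOAc in refluxing EtOH, and flavanone 9 is isolated.
- Soft enolisation (TMSOTf, Et3N, CH2Cl2, 0 °C) converts 9 into the trimethylsilyl enol ether F3. This avoids the retro-oxa-Michael opening that a lithium enolate suffers.
- F3 is dehydrogenated at 25 °C with IBX·4-methoxypyridine N-oxide in DMSO to give 10.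

**Step 1.** The likely failure is that O-alkylation dominates on this acidic, hindered phenoxide. The fallback sets out from 1 and comes back at 3.
- Compound 1 is iodinated once more (I2, KI, aqueous NaOH, 25 °C) to 4-hydroxy-3,5-diiodobenzaldehyde F4.
- One of the two equivalent iodides is replaced by a Stille coupling with tributyl(3-methylbut-2-enyl)stannane (1 equiv, Pd(PPh3)4, DMF, 80 °C).
- Unreacted F4 is recycled, and the mono-coupled product is 3.

## Further compounds
F1 | step 6 | racemic 5,7-bis(allyloxy)-2-{4-(allyloxy)-3-(1-hydroxy-3-methylbut-2-enyl)-5-prenylphenyl}-4H-chromen-4-one | O=c1cc(-c2cc(CC=C(C)C)c(OCC=C)c(C(O)C=C(C)C)c2)oc2cc(OCC=C)cc(OCC=C)c12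
F2 | step 6 | 5,7-bis(allyloxy)-2-{4-(allyloxy)-3-(3-methylbut-2-enoyl)-5-prenylphenyl}-4H-chromen-4-one | O=c1cc(-c2cc(CC=C(C)C)c(OCC=C)c(C(=O)C=C(C)C)c2)oc2cc(OCC=C)cc(OCC=C)c12
F3 | step 5 | 4-(trimethylsilyloxy)-2H-chromene (silyl enol ether) of flavanone 9 | C[Si](C)(C)OC1=CC(c2cc(I)c(OCC=C)c(CC=C(C)C)c2)Oc2cc(OCC=C)cc(OCC=C)c21
F4 | step 1 | 4-hydroxy-3,5-diiodobenzaldehyde | O=Cc1cc(I)c(O)c(I)c1
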